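**Retrosynthetic overview**

1. Labels: ring A is the resorcinol ring of the benzoyl unit and ring B the central resorcinol ring; Ca is the CH bearing the 3,5-dihydroxyphenyl group, Cb the neighbouring CH bearing a 4-hydroxyphenyl group, Cc the CH common to the five- and seven-membered rings, and Cd the seven-ring CH bearing the other 4-hydroxyphenyl group. The target (Ca S, Cb S, Cc R, Cd S) should come from 26 by removal of two tosyl and five methyl groups.
2. Key disconnection: the Cb–Cc bond (five-membered ring) and the Cd–ring A bond (seven-membered ring) are made in one acid-triggered cascade from the 2,3-diaryl-4-styryl-5-aroyl-2,3-dihydrobenzofuran 23.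
3. Enabling feature: Cb and Cd both carry a para-oxygenated phenyl ring, so each can be a stabilized benzylic cation in turn. Cc lies between them as the ring-proximal carbon of a 4-oxystyrene. Ring B has an oxygen ortho to the carbon bonded to Ca, so Cb can be stored as a cyclic benzylic ether (the dihydrofuran). Ring A is a resorcinol ring whose carbon ortho to the carbonyl is para and ortho to its two oxygens.
4. 23 should come from a Horner–Wadsworth–Emmons olefination, a carbonylative Suzuki coupling, an enantioselective Rh-carbene C–H insertion into the PMB ether on ring B (sets Ca, the only stereocentre carried into the key step), and a hydrazone made from the lactol of an aryl Grignard and phthalide 8; 8 comes from 3,5-dimethoxybenzyl alcohol.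
5. Order of ring formation: lactone (temporary, step 2; opened in step 7), dihydrofuran (temporary, step 9), then the five-membered carbocycle and the seven-membered ketone ring together in step 14, which also opens the dihydrofuran.

Key step: step 14

Assumption: Rh2(PTAD)4, dirhodium tetrakis[2-(adamantan-1-yl)-2-phthalimidoacetate], is taken to give the dihydrobenzofuran as its cis-2,3 isomer; the catalyst antipode that furnishes the (3S) product is the one used, and the C2 configuration is irrelevant because C2 is ionized in step 14.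

**Step 1**
Reactants: 1 3,5-dimethoxybenzyl alcohol
Product: 2 (2,6-dibromo-3,5-dimethoxyphenyl)methanol
Conditions: NBS (2.1 equiv), MeCN, 0 °C to rt
Reagents that add atoms: N-bromosuccinimide, O=C1CCC(=O)N1Br
Why: Electrophilic aromatic bromination should go twice to the positions that are para to one methoxy group and ortho to the other (the two carbons flanking CH2OH), giving the symmetrical dibromide with no stereocentre involved.

**Step 2**
Reactants: 2 (2,6-dibromo-3,5-dimethoxyphenyl)methanol
Product: 5 4-bromo-5,7-dimethoxyisobenzofuran-1(3H)-one, via aryllithium alkoxide 3 (not isolated), via hydroxy acid 4 (not isolated)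
Conditions: n-BuLi (2.1 equiv), THF, −78 °C; CO2; then 2 M HCl, rt
Reagents that add atoms: carbon dioxide, O=C=O
Why: After deprotonation of the alcohol, a single bromine–lithium exchange (Parham-type; a second exchange would need a trianion) should give 3, and carboxylation followed by acid-promoted lactonization of 4 gives the phthalide.

**Step 3**
Reactants: 5 4-bromo-5,7-dimethoxyisobenzofuran-1(3H)-one
Product: 6 4-bromo-7-hydroxy-5-methoxyisobenzofuran-1(3H)-one
Conditions: BCl3 (1.5 equiv), CH2Cl2, −78 to 0 °C; H2O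
Reagents that add atoms: none
Why: Chelation-controlled demethylation: boron held between the lactone carbonyl and the neighbouring C7 methoxy group should cleave only that ether, which differentiates the two ring B oxygens.

**Step 4**
Reactants: 6 4-bromo-7-hydroxy-5-methoxyisobenzofuran-1(3H)-one, 7 4-methoxybenzyl chloride
Product: 8 4-bromo-5-methoxy-7-(4-methoxybenzyloxy)isobenzofuran-1(3H)-one
Conditions: K2CO3, NaI (cat.), DMF, 50 °C
Reagents that add atoms: none
Why: Williamson etherification of the chelated phenol installs the PMB group, whose CH2 and aryl ring later become Cb and its 4-oxyphenyl substituent.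

**Step 5**
Reactants: 9 5-bromobenzene-1,3-diol
Product: 10 5-bromo-1,3-phenylene bis(4-methylbenzenesulfonate)
Conditions: TsCl (2.2 equiv), Et3N, DMAP (cat.), CH2Cl2, 0 °C to rt
Reagents that add atoms: 4-methylbenzenesulfonyl chloride, Cc1ccc(S(=O)(=O)Cl)cc1
Why: O-Sulfonylation of both phenols gives the aryl ring that will sit on Ca in an electron-poor form, which step 14 relies on.

**Step 6**
Reactants: 8 4-bromo-5-methoxy-7-(4-methoxybenzyloxy)isobenzofuran-1(3H)-one, 10 5-bromo-1,3-phenylene bis(4-methylbenzenesulfonate)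
Product: 12 racemic 4-bromo-1-[3,5-bis(tosyloxy)phenyl]-1-hydroxy-5-methoxy-7-(4-methoxybenzyloxy)-1,3-dihydroisobenzofuran (lactol form of the hydroxy ketone), via arylmagnesium chloride 11 (not isolated)
Conditions: 10, iPrMgCl·LiCl (1.05 equiv), THF, −15 °C; then 8, −40 to 0 °C; aq. NH4Cl
Reagents that add atoms: none
Why: Bromine–magnesium exchange is tolerated by aryl sulfonates, and a single Grignard addition to the lactone should stop at the chelated magnesium hemiketal, giving the lactol (its hemiketal centre is racemic and is destroyed in step 7).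

**Step 7**
Reactants: 12 racemic lactol
Product: 13 hydrazone of [3-bromo-2-(hydroxymethyl)-4-methoxy-6-(4-methoxybenzyloxy)phenyl][3,5-bis(tosyloxy)phenyl]methanone
Conditions: N2H4·H2O (3 equiv), AcOH (0.2 equiv), EtOH/THF, 50 °C
Reagents that add atoms: hydrazine, NN
Why: Hydrazone formation should proceed by hemiketal exchange through the planar cyclic oxocarbenium ion of the lactol and then ring opening, so the doubly ortho-substituted ketone never has to be attacked in its open, twisted form.

**Step 8**
Reactants: 13 hydrazone alcohol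
Product: 14 O-triisopropylsilyl ether of 13
Conditions: TIPSCl, imidazole, DMF, rt
Reagents that add atoms: chlorotri(propan-2-yl)silane, CC(C)[Si](Cl)(C(C)C)C(C)C
Why: Imidazole-mediated silylation of the primary alcohol protects it from O–H insertion in step 9, and the bulky, weakly basic silyl ether should not form an oxonium ylide with the carbene.

**Step 9**
Reactants: 14 O-triisopropylsilyl hydrazone
Product: 16 (2R,3S)-5-bromo-6-methoxy-2-(4-methoxyphenyl)-3-[3,5-bis(tosyloxy)phenyl]-4-(triisopropylsilyloxymethyl)-2,3-dihydrobenzofuran, via diaryldiazomethane 15 (not isolated)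
Conditions: MnO2, CH2Cl2, 0 °C; filter; Rh2(PTAD)4 (1 mol %, antipode that gives 3S), CH2Cl2, −20 °C to rt
Reagents that add atoms: none
Why: Oxidation of the hydrazone gives diazo compound 15, and the dirhodium donor/donor carbene should insert into a benzylic C–H bond of the PMB ether (1,5-C–H insertion) to close the dihydrofuran; the chiral carboxylate ligands select the carbene face and so set Ca (C3, S), with the cis-2,3 isomer expected.

**Step 10**
Reactants: 16 bromo dihydrobenzofuran, 17 (3,5-dimethoxyphenyl)boronic acid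
Product: 18 (2R,3S)-5-(3,5-dimethoxybenzoyl)-6-methoxy-2-(4-methoxyphenyl)-3-[3,5-bis(tosyloxy)phenyl]-4-(triisopropylsilyloxymethyl)-2,3-dihydrobenzofuran
Conditions: PdCl2(dppf) (5 mol %), CO (1 atm), K2CO3, anisole, 80 °C
Reagents that add atoms: carbon monoxide, [C-]#[O+]
Why: Carbonylative Suzuki–Miyaura coupling: the hindered, electron-rich arylpalladium bromide should insert CO before transmetalation and give the diaryl ketone (ring A and its carbonyl), while the aryl tosylates do not add to the dppf–palladium catalyst.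

**Step 11**
Reactants: 18 silyl ether ketone
Product: 19 (2R,3S)-5-(3,5-dimethoxybenzoyl)-4-(hydroxymethyl)-6-methoxy-2-(4-methoxyphenyl)-3-[3,5-bis(tosyloxy)phenyl]-2,3-dihydrobenzofuran (in equilibrium with its cyclic hemiketal)
Conditions: TBAF, AcOH, THF, 0 °C
Reagents that add atoms: none
Why: Buffered fluoride desilylation frees the benzylic alcohol without touching the aryl sulfonates or the base-sensitive C3–H.

**Step 12**
Reactants: 19 hydroxymethyl ketone
Product: 20 (2R,3S)-5-(3,5-dimethoxybenzoyl)-6-methoxy-2-(4-methoxyphenyl)-3-[3,5-bis(tosyloxy)phenyl]-2,3-dihydrobenzofuran-4-carbaldehyde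
Conditions: MnO2, CH2Cl2, rt
Reagents that add atoms: none
Why: Benzylic alcohol oxidation of the open hydroxy ketone form; the tertiary hemiketal form cannot be over-oxidized and the dihydrofuran is inert to MnO2.

**Step 13**
Reactants: 20 keto aldehyde, 21 diethyl (4-methoxybenzyl)phosphonate
Product: 23 (2R,3S)-5-(3,5-dimethoxybenzoyl)-6-methoxy-2-(4-methoxyphenyl)-4-[(E)-2-(4-methoxyphenyl)ethenyl]-3-[3,5-bis(tosyloxy)phenyl]-2,3-dihydrobenzofuran, via phosphonate carbanion 22 (not isolated)
Conditions: 21, NaH, THF, 0 °C; then 20, 0 °C to rt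
Reagents that add atoms: none
Why: Horner–Wadsworth–Emmons olefination of the aldehyde (the hindered diaryl ketone does not react) should give the (E)-stilbene, and the preformed carbanion is too weak a base to remove C3–H.

**Step 14**
Reactants: 23 styryl aroyl dihydrobenzofuran
Product: 26 (Ca S, Cb S, Cc R, Cd S) cascade product with the five-membered carbocycle and the seven-membered ketone ring closed, free OH on ring B next to the carbon bearing Ca, five OMe groups and the bis(tosyloxy)phenyl group on Ca, via benzylic cation 24 (not isolated), via benzylic cation 25 (not isolated)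
Conditions: TFA (10 equiv), CH2Cl2/1,1,1,3,3,3-hexafluoropropan-2-ol (4:1), −20 to 0 °C
Reagents that add atoms: none
Why: TFA protonates the dihydrofuran oxygen and the C2–O bond ionizes to the 4-methoxybenzylic cation 24 (Cb), which is attacked by the ring-proximal carbon of the ortho (E)-4-methoxystyryl group in a 5-exo-trig cation–olefin closure of the five-membered ring (6-endo would give an unstabilized cation); the resulting 4-methoxybenzylic cation 25 (Cd) alkylates ring A at the carbon ortho to the carbonyl, closing the seven-membered ring by Friedel–Crafts reaction. The closest known reaction type is the acid-induced rearrangement of 2-aryl-4-styryl-2,3-dihydrobenzofurans of the ε-viniferin class into indane stilbene dimers by the same ionization, cation–olefin and Friedel–Crafts sequence. Ca is not touched and controls the rest: the aryl group on Cb should end trans to the aryl on Ca, and the side chain on Cc trans to the aryl on Cb, because the all-trans arrangement avoids eclipsing of neighbouring aryl groups in the envelope-like transition state and is also the thermodynamic one if the first closure reverses. Cd is set in the Friedel–Crafts step: cation 25 holds the Cc–H bond in its plane to minimize allylic 1,3-strain, and ring A, tethered through ring B, can only reach the face turned towards ring B, which places Cd–H anti to Cc–H as in the target. The selectivity needed is capture of cation 25 by ring A and not by the aryl group on Ca, which is cis to the cationic side chain and would give a bicyclo[3.2.1]octane; the two electron-withdrawing tosyloxy groups switch that ring off, while ring A keeps two methoxy donors. Loss of the proton on Ca from cation 24 is the main threat to enantiopurity and is countered by the low temperature, the non-basic medium and the speed of the 5-exo closure.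

**Step 15**
Reactants: 26 cascade product
Product: 27 (Ca S, Cb S, Cc R, Cd S) bis-phenol with the 3,5-dihydroxyphenyl group on Ca and five OMe groups
Conditions: KOH (10 equiv), MeOH/THF/H2O, 60 °C, Ar; then 1 M HCl
Reagents that add atoms: none
Why: Hydroxide attacks sulfur of the two aryl sulfonates (S–O cleavage) and frees both phenols; the diaryl ketone cannot enolize and no benzylic C–H is acidic enough to epimerize under these conditions.

**Step 16**
Reactants: 27 pentamethyl ether
Product: 28 CNP0116600.1 (Ca S, Cb S, Cc R, Cd S)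
Conditions: BBr3 (15 equiv), CH2Cl2, −78 °C to rt; MeOH, then H2O
Reagents that add atoms: none
Why: Lewis-acid demethylation of the five aryl methyl ethers by BBr3 should leave the ketone and the four C–H stereocentres untouched.

**Compound list**

1 | 3,5-dimethoxybenzyl alcohol | COc1cc(CO)cc(OC)c1 | starting material
2 | (2,6-dibromo-3,5-dimethoxyphenyl)methanol | COc1cc(OC)c(Br)c(CO)c1Br | intermediate
3 | lithium (2-bromo-6-lithio-3,5-dimethoxyphenyl)methanolate | [Li]OCc1c(Br)c(OC)cc(OC)c1[Li] | intermediate
4 | 3-bromo-2-(hydroxymethyl)-4,6-dimethoxybenzoic acid | OCc1c(Br)c(OC)cc(OC)c1C(=O)O | intermediate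
5 | 4-bromo-5,7-dimethoxyisobenzofuran-1(3H)-one | O=C1OCc2c(Br)c(OC)cc(OC)c21 | intermediate
6 | 4-bromo-7-hydroxy-5-methoxyisobenzofuran-1(3H)-one | O=C1OCc2c(Br)c(OC)cc(O)c21 | intermediate
7 | 4-methoxybenzyl chloride | COc1ccc(CCl)cc1 | starting material
8 | 4-bromo-5-methoxy-7-(4-methoxybenzyloxy)isobenzofuran-1(3H)-one | O=C1OCc2c(Br)c(OC)cc(OCc3ccc(OC)cc3)c21 | intermediate
9 | 5-bromobenzene-1,3-diol | Oc1cc(O)cc(Br)c1 | starting material
10 | 5-bromo-1,3-phenylene bis(4-methylbenzenesulfonate) | Brc1cc(OS(=O)(=O)c2ccc(C)cc2)cc(OS(=O)(=O)c2ccc(C)cc2)c1 | intermediate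
11 | [3,5-bis(tosyloxy)phenyl]magnesium chloride | Cl[Mg]c1cc(OS(=O)(=O)c2ccc(C)cc2)cc(OS(=O)(=O)c2ccc(C)cc2)c1 | intermediate
12 | racemic 4-bromo-1-[3,5-bis(tosyloxy)phenyl]-1-hydroxy-5-methoxy-7-(4-methoxybenzyloxy)-1,3-dihydroisobenzofuran | OC1(c2cc(OS(=O)(=O)c3ccc(C)cc3)cc(OS(=O)(=O)c3ccc(C)cc3)c2)OCc2c(Br)c(OC)cc(OCc3ccc(OC)cc3)c21 | intermediate
13 | hydrazone of [3-bromo-2-(hydroxymethyl)-4-methoxy-6-(4-methoxybenzyloxy)phenyl][3,5-bis(tosyloxy)phenyl]methanone | NN=C(c1cc(OS(=O)(=O)c2ccc(C)cc2)cc(OS(=O)(=O)c2ccc(C)cc2)c1)c1c(CO)c(Br)c(OC)cc1OCc1ccc(OC)cc1 | intermediate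
14 | O-triisopropylsilyl ether of 13 | NN=C(c1cc(OS(=O)(=O)c2ccc(C)cc2)cc(OS(=O)(=O)c2ccc(C)cc2)c1)c1c(CO[Si](C(C)C)(C(C)C)C(C)C)c(Br)c(OC)cc1OCc1ccc(OC)cc1 | intermediate
15 | diaryldiazomethane from 14 | [N-]=[N+]=C(c1cc(OS(=O)(=O)c2ccc(C)cc2)cc(OS(=O)(=O)c2ccc(C)cc2)c1)c1c(CO[Si](C(C)C)(C(C)C)C(C)C)c(Br)c(OC)cc1OCc1ccc(OC)cc1 | intermediate
16 | (2R,3S)-5-bromo-6-methoxy-2-(4-methoxyphenyl)-3-[3,5-bis(tosyloxy)phenyl]-4-(triisopropylsilyloxymethyl)-2,3-dihydrobenzofuran | COc1ccc([C@@H]2Oc3cc(OC)c(Br)c(CO[Si](C(C)C)(C(C)C)C(C)C)c3[C@@H]2c2cc(OS(=O)(=O)c4ccc(C)cc4)cc(OS(=O)(=O)c4ccc(C)cc4)c2)cc1 | intermediate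
17 | (3,5-dimethoxyphenyl)boronic acid | COc1cc(OC)cc(B(O)O)c1 | starting material
18 | (2R,3S)-5-(3,5-dimethoxybenzoyl)-6-methoxy-2-(4-methoxyphenyl)-3-[3,5-bis(tosyloxy)phenyl]-4-(triisopropylsilyloxymethyl)-2,3-dihydrobenzofuran | COc1ccc([C@@H]2Oc3cc(OC)c(C(=O)c4cc(OC)cc(OC)c4)c(CO[Si](C(C)C)(C(C)C)C(C)C)c3[C@@H]2c2cc(OS(=O)(=O)c4ccc(C)cc4)cc(OS(=O)(=O)c4ccc(C)cc4)c2)cc1 | intermediate
19 | (2R,3S)-5-(3,5-dimethoxybenzoyl)-4-(hydroxymethyl)-6-methoxy-2-(4-methoxyphenyl)-3-[3,5-bis(tosyloxy)phenyl]-2,3-dihydrobenzofuran | COc1ccc([C@@H]2Oc3cc(OC)c(C(=O)c4cc(OC)cc(OC)c4)c(CO)c3[C@@H]2c2cc(OS(=O)(=O)c4ccc(C)cc4)cc(OS(=O)(=O)c4ccc(C)cc4)c2)cc1 | intermediate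
20 | (2R,3S)-5-(3,5-dimethoxybenzoyl)-6-methoxy-2-(4-methoxyphenyl)-3-[3,5-bis(tosyloxy)phenyl]-2,3-dihydrobenzofuran-4-carbaldehyde | COc1ccc([C@@H]2Oc3cc(OC)c(C(=O)c4cc(OC)cc(OC)c4)c(C=O)c3[C@@H]2c2cc(OS(=O)(=O)c4ccc(C)cc4)cc(OS(=O)(=O)c4ccc(C)cc4)c2)cc1 | intermediate
21 | diethyl (4-methoxybenzyl)phosphonate | CCOP(=O)(Cc1ccc(OC)cc1)OCC | starting material
22 | sodium salt of the carbanion of 21 | CCOP(=O)([CH-]c1ccc(OC)cc1)OCC.[Na+] | intermediate
23 | (2R,3S)-5-(3,5-dimethoxybenzoyl)-6-methoxy-2-(4-methoxyphenyl)-4-[(E)-2-(4-methoxyphenyl)ethenyl]-3-[3,5-bis(tosyloxy)phenyl]-2,3-dihydrobenzofuran | COc1ccc([C@@H]2Oc3cc(OC)c(C(=O)c4cc(OC)cc(OC)c4)c(/C=C/c4ccc(OC)cc4)c3[C@@H]2c2cc(OS(=O)(=O)c4ccc(C)cc4)cc(OS(=O)(=O)c4ccc(C)cc4)c2)cc1 | intermediate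
24 | ring-opened 4-methoxybenzylic cation at Cb (free ring B phenol, Ca S), trifluoroacetate | COc1ccc([CH+][C@@H](c2cc(OS(=O)(=O)c3ccc(C)cc3)cc(OS(=O)(=O)c3ccc(C)cc3)c2)c2c(O)cc(OC)c(C(=O)c3cc(OC)cc(OC)c3)c2/C=C/c2ccc(OC)cc2)cc1.[O-]C(=O)C(F)(F)F | intermediate
25 | all-trans indane with exocyclic 4-methoxybenzylic cation at Cd, trifluoroacetate | COc1ccc([CH+][C@@H]2c3c(C(=O)c4cc(OC)cc(OC)c4)c(OC)cc(O)c3[C@H](c3cc(OS(=O)(=O)c4ccc(C)cc4)cc(OS(=O)(=O)c4ccc(C)cc4)c3)[C@H]2c2ccc(OC)cc2)cc1.[O-]C(=O)C(F)(F)F | intermediate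
26 | (Ca S, Cb S, Cc R, Cd S) cascade product: target skeleton with free ring B OH next to the Ca-bearing carbon, five OMe groups and a 3,5-bis(tosyloxy)phenyl group on Ca | O=C1c2cc(OC)cc(OC)c2[C@H](c2ccc(OC)cc2)[C@@H]2c3c1c(OC)cc(O)c3[C@H](c1cc(OS(=O)(=O)c4ccc(C)cc4)cc(OS(=O)(=O)c4ccc(C)cc4)c1)[C@H]2c1ccc(OC)cc1 | intermediate
27 | (Ca S, Cb S, Cc R, Cd S) detosylated pentamethyl ether | O=C1c2cc(OC)cc(OC)c2[C@H](c2ccc(OC)cc2)[C@@H]2c3c1c(OC)cc(O)c3[C@H](c1cc(O)cc(O)c1)[C@H]2c1ccc(OC)cc1 | intermediate
28 | CNP0116600.1 (Ca S, Cb S, Cc R, Cd S) | O=C1c2cc(O)cc(O)c2[C@H](c2ccc(O)cc2)[C@@H]2c3c1c(O)cc(O)c3[C@H](c1cc(O)cc(O)c1)[C@H]2c1ccc(O)cc1 | target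

**Step count and risks**

Total step count: 16. Longest linear sequence: 15 steps (steps 1–4 and 6–16, from 3,5-dimethoxybenzyl alcohol); step 5 is a one-step side branch.

The three steps most likely to fail:

Step 14 (key cascade). The seven-membered Friedel–Crafts closure on the carbonyl-deactivated ring A may be slower than proton loss or solvent capture of cation 25. In addition, proton loss next to Ca from cation 24, followed by re-protonation, would erode the enantiomeric purity. Fallback: the cascade is split in two. Starting from 23, camphorsulfonic acid (cat.) in MeOH/CH2Cl2 at 0 °C should open the dihydrofuran and close the five-membered ring, with cation 25 trapped by methanol as the benzylic methyl ether F1 (both epimers at Cd). After isolation, F1 is re-ionized under anhydrous conditions (BF3·OEt2, CH2Cl2/1,1,1,3,3,3-hexafluoropropan-2-ol, −40 °C), where only the Friedel–Crafts closure remains, and the route is rejoined at 26.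

Step 9 (carbene C–H insertion). Enantioface discrimination may be poor, and carbene dimerization to the azine may compete, because the carbene carbon is flanked by two ortho substituents. Fallback: catalyst control is given up. From 14, the diazo compound 15 is decomposed by slow addition to achiral Rh2(OAc)4 in CH2Cl2, which should give the racemic cis-dihydrobenzofuran, that is 16 together with its enantiomer F2. The enantiomers are separated by preparative chromatography on a chiral stationary phase, and the route is rejoined at 16.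

Step 10 (carbonylative coupling). Oxidative addition at the doubly ortho-substituted, electron-rich aryl bromide may be slow, and direct biaryl coupling without CO uptake may compete. Fallback: from 16, bromine–lithium exchange (n-BuLi, THF, −90 °C, which is faster than attack on the sulfonates) gives aryllithium F3, which is added to 3,5-dimethoxybenzaldehyde to give carbinol F4 (both epimers at the carbinol carbon). TBAF/AcOH removes the silyl group to give diol F5, and MnO2 oxidizes both benzylic alcohols at once, which rejoins the route at keto aldehyde 20.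

**Further compounds**

F1 | step 14 | all-trans indane methyl ether: ring B phenol, uncyclized 3,5-dimethoxybenzoyl group, CH(OMe)(4-methoxyphenyl) on Cc (both epimers at Cd) | COC(c1ccc(OC)cc1)[C@@H]1c2c(C(=O)c3cc(OC)cc(OC)c3)c(OC)cc(O)c2[C@H](c2cc(OS(=O)(=O)c3ccc(C)cc3)cc(OS(=O)(=O)c3ccc(C)cc3)c2)[C@H]1c1ccc(OC)cc1
F2 | step 9 | (2S,3R) enantiomer of 16 | COc1ccc([C@H]2Oc3cc(OC)c(Br)c(CO[Si](C(C)C)(C(C)C)C(C)C)c3[C@H]2c2cc(OS(=O)(=O)c4ccc(C)cc4)cc(OS(=O)(=O)c4ccc(C)cc4)c2)cc1
F3 | step 10 | C5 aryllithium from 16 | COc1ccc([C@@H]2Oc3cc(OC)c([Li])c(CO[Si](C(C)C)(C(C)C)C(C)C)c3[C@@H]2c2cc(OS(=O)(=O)c4ccc(C)cc4)cc(OS(=O)(=O)c4ccc(C)cc4)c2)cc1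
F4 | step 10 | (2R,3S)-5-[(3,5-dimethoxyphenyl)(hydroxy)methyl] analogue of 18 (carbinol epimers) | COc1ccc([C@@H]2Oc3cc(OC)c(C(O)c4cc(OC)cc(OC)c4)c(CO[Si](C(C)C)(C(C)C)C(C)C)c3[C@@H]2c2cc(OS(=O)(=O)c4ccc(C)cc4)cc(OS(=O)(=O)c4ccc(C)cc4)c2)cc1
F5 | step 10 | (2R,3S) diol from F4 after desilylation | COc1ccc([C@@H]2Oc3cc(OC)c(C(O)c4cc(OC)cc(OC)c4)c(CO)c3[C@@H]2c2cc(OS(=O)(=O)c4ccc(C)cc4)cc(OS(=O)(=O)c4ccc(C)cc4)c2)cc1
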